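## Structural features

The target (C48H34O28) is a linear chain of eight benzene rings, A to H, joined only by seven diaryl ether oxygens and carrying twenty-one free phenolic hydroxyls; it has no stereocentre and no ring-to-ring C–C bond. Ring A is a 2,4,6-trihydroxyphenoxy end group and ring H a 3,4,5-trihydroxyphenoxy end group. Rings B, D and F are 3,5-dihydroxy-1,4-phenylenedioxy units: position 1 holds the oxygen to the preceding ring, position 4 the oxygen to the following ring, positions 2 and 6 are C–H. Rings C, E and G carry oxygen on five neighbouring carbons: position 1 holds the oxygen from position 4 of the preceding ring, position 2 the oxygen to position 1 of the next ring, positions 3 to 5 are hydroxylated and position 6 is the only C–H. The fragile groups are the pyrogallol- and hydroxyquinol-like arrays, which air oxidises to quinones in base, so every hydroxyl travels as a methyl ether until the last step; the only stereocentre anywhere on the route is the quaternary carbon of the cyclobutenone intermediates, racemic and transient. The real difficulty is the ether bonds between very electron-rich rings at oxygens flanked by two ortho substituents, above all B4–O–C1, D4–O–E1 and F4–O–G1, where a 2,6-dimethoxyphenol oxygen must be joined to a ring carbon that sits next to a second aryloxy group. The key step exploits the G1 to G6 array: the four squarate carbons become G2 to G5 with their oxygens and the two carbons of a 1-aryloxyvinyl group become G1 (already bonded to the F4 oxygen) and G6, so F4–O–G1 is never formed by a coupling. The same logic serves rings C and E.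

## Logic of the disconnections

49 is traced to 48 by cutting all twenty-one O–CH3 bonds. Methyl is the only group that every building block already carries and that survives organolithiums and heat. The forward step must cleave every ether exhaustively with air excluded.

48 is cut at G2–O–H1 into 46 and 47. Ring H is a catalogue boronic acid that is unhindered at boron, so one whole ring is removed in a single operation. The forward step is an oxidative copper coupling on a phenol flanked by an aryloxy and a methoxy group.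

46 goes back to 44 by exchanging the roles of the two ring G oxygens that the ring construction leaves differentiated: the G5–O–CH3 bond is cut and the acetal is restored on G2. The forward step must methylate the G5 hydroxyl and then remove the G2 acetal with acid without touching methyl ethers.

44 goes back to 41 by cutting G5–G6 and folding G2 to G5 back into a four-membered ring. This is chosen because five contiguous oxygens are exactly what a squarate plus an oxygenated vinyl group deliver. Ring G is reduced to 12 and a two-carbon enol ether, and the hindered ether at G1 is reduced to an ordinary phenol oxygen. The forward step needs outward rotation of the C4 oxygen substituent and a substrate that survives 110 °C.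

41 is cut between the quaternary ring carbon and the vinyl carbon, and at the O–CH2 bond of the acetal, giving 38 and 12. The forward step needs a 1-aryloxyvinyl anion that adds once, in 1,2 fashion, and an alkoxide that can be capped in the same flask.

38 goes back to 37 (C–Sn and C–H bonds across an alkyne) and 37 to 34 (loss of two chlorines). The alkyne is the smallest precursor of a 1-metallovinyl ether. The forward demand is tin on the oxygen-bearing carbon.

34 is cut at E2–O–F1 into 33 and 5. Ring F arrives with its 4-oxygen already carrying the masked alkyne, so no free hexamer phenol and no protecting-group exchange is needed on a large intermediate. The coupling must tolerate the dichlorovinyl ether.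

33 is taken back through 31, 28, 25, 24 and 21 to 20 and 5 by the same cuts: E5/E2 oxygen adjustment, E5–E6 ring opening, squarate addition, stannane, alkyne and the C2–O–D1 coupling. One sequence of reactions therefore serves rings D and E.

20 is taken back through 18, 15, 11, 10 and 7 to 6 and 5 in the same way, for rings B and C. Ring A is the catalogue phenol 6.

5 goes back to 4 (B–O bonds of the pinacol ester) and 4 to 1 and 2 (aryl O–vinyl bond). The trichloroethylene chemistry is thus done once, on a small molecule, and serves rings B, D and F.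

## Other disconnections considered

Alternative 1: The cut removes both ether oxygens from ring E (E1–O and E2–O) and makes ring E a linchpin, 3,4-difluoro-6-methoxyphthalaldehyde A1. Forward, the D4 phenoxide of the permethylated tetramer A–D phenol A2 would displace the fluoride para to one formyl group (E1). The F1 phenoxide of the permethylated trimer F–H phenol A3 would then displace the fluoride ortho to the other formyl group (E2) in the same flask, giving the octamer dialdehyde A4. A twofold Dakin oxidation would then turn the formyl groups into the E3 and E4 hydroxyls.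
- In its favour: a 4 + 1 + 3 assembly, both bonds of the vicinal bis(aryloxy) motif made without a metal, and no tin or cryogenic organolithium on large intermediates.
- Against it here: the order of the two displacements rests only on the difference between para and ortho activation, while the nucleophile meant to go first (the doubly ortho-substituted D4 phenoxide) is the poorer one. Double addition of A2 or exchange of positions is a real possibility. The second displacement occurs on a ring already made more electron-rich by the first aryloxy group, and an ortho-dialdehyde under peroxide can divert to lactol or phthalide-type products.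
- Against it here, structurally: A2 and A3 each contain a ring of the same five-oxygen type (C and G), so the same problem must be solved twice more by other means.
- Comparison: on structure the chosen plan is stronger, since one reaction builds C, E and G alike. On mechanism the chosen ring expansion has its regiochemistry fixed by connectivity, whereas this plan has an open regiochemical question. On convergence and longest linear sequence this alternative is the better plan, and on operational simplicity (no tin) it is also better. At the final deprotection the two are equal.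

Alternative 2: The cut is the A4–A5 carbon–carbon bond of ring A. Forward, base-mediated Claisen condensation of the triketide diester A5 (C2 onto the C7 ester, 6-exo-trig, then enolisation) would give the octamer A6 with ring A as a methyl 2,4,6-trihydroxy-3-aryloxybenzoate.
- In its favour: it mirrors polyketide folding, uses only mild base, and A5 is symmetric about C4, so either enolate gives the same ring. On certainty of regiochemistry it is the equal of the chosen plan. It is better in that ring A emerges unprotected, leaving three fewer methyl ethers to cleave.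
- Against it here: ring A is the one ring that can be bought complete. A5 carries the whole heptamer B–H on an α-aryloxy-β,δ-diketone, so every difficult ether bond must exist before the key step. 3,5-Dioxo esters tend to lactonise to 4-hydroxypyranones or to suffer retro-Claisen cleavage, and the ester must then be removed by hydrolysis and decarboxylation.
- Comparison: on structure it addresses none of the real difficulty, whereas the chosen plan addresses its core. On mechanism both are well-understood closures of a six-membered ring. On step economy it is worse, adding late steps to a ring that costs none in the chosen plan.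

Alternative 3: The cut is the four hydroxyl C–O bonds at C4, E4, G4 and H4. Forward, peracid would convert the four aldehydes of the octamer tetraaldehyde A7 into aryl formates, and methanolysis would give the octamer tetraphenol A8.
- In its favour: each formyl group is para to position 1 of its ring, so the bonds B4–O–C1, D4–O–E1, F4–O–G1 and G2–O–H1 could be made by fluoride displacement on formyl-activated rings. The Dakin reaction of 2,6-dialkoxybenzaldehydes is dependable. Four oxygens appear in one operation and A8 can go straight to the final ether cleavage with four fewer methyl groups; on these two points it is better than the chosen plan. It also avoids organometallic steps.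
- Against it here: the formyl groups are meta to C2, E2 and G2, so the second ether bond of each five-oxygen ring gets no activation and stays as hard as before. Peracid on a molecule with many tri- and tetra-alkoxybenzene rings risks ring oxidation to quinones. The key step itself builds no skeletal bond, so the strategic burden falls on earlier steps it does not define.
- Comparison: on structure the chosen plan solves the vicinal bis(aryloxy) rings completely, this one half-way. On mechanism both key steps are reliable in their class and are equal. On step economy at the unveiling stage this alternative is better; over the whole route the unsolved meta ether bonds would probably cost more steps than they save.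

Key step: step 19

Remarks on the chemistry (assumptions, one line each):
- Shorthand: "dimer A–B", "tetramer A–D" and "hexamer A–F" are the permethylated chains ending at the B4, D4 or F4 oxygen; "trimer A–C", "pentamer A–E" and "heptamer A–G" end in ring C, E or G; every hydroxyl not mentioned is a methyl ether.
- The dichlorovinyl ethers are drawn as the (E) isomers expected from anti addition of phenoxide to dichloroacetylene; the geometry is lost in the next step.
- Cyclobutenones 15, 28 and 41 are racemic; their single stereocentre vanishes on ring expansion.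
- Compound 1 (the pinacol boronate of syringol) is taken as a catalogue compound.
- Atom bookkeeping for 41 and 44: carbonyl carbon to G5, the two methoxy carbons to G4 and G3, the acetal carbon to G2, the vinyl carbons to G1 and G6; the structures are consistent with formation of the G5–G6 bond and needed no correction.

## Route

Step 1
Reactants: 1 2,6-dimethoxy-4-(4,4,5,5-tetramethyl-1,3,2-dioxaborolan-2-yl)phenol; 2 trichloroethylene
Product: 4 2-[4-[(E)-1,2-dichloroethenyl]oxy-3,5-dimethoxyphenyl]-4,4,5,5-tetramethyl-1,3,2-dioxaborolane, via dichloroacetylene 3 (not isolated)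
Conditions: K2CO3, DMF, 70 °C
Reagents that add atoms: none
Why: Carbonate eliminates HCl from 2 to give dichloroacetylene 3, to which the phenoxide adds anti (nucleophilic addition to a haloalkyne, the standard route to aryl (E)-1,2-dichlorovinyl ethers); the pinacol boronate tolerates anhydrous carbonate, and the masked alkyne for rings B, D and F is installed once on a small molecule.

Step 2
Reactants: 4 2-[4-[(E)-1,2-dichloroethenyl]oxy-3,5-dimethoxyphenyl]-4,4,5,5-tetramethyl-1,3,2-dioxaborolane
Product: 5 [4-[(E)-1,2-dichloroethenyl]oxy-3,5-dimethoxyphenyl]boronic acid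
Conditions: NaIO4, NH4OAc, acetone/H2O, rt
Reagents that add atoms: water, O
Why: Periodate cleaves the pinacol released at equilibrium and so drives hydrolysis of the ester (oxidative deprotection of a pinacol boronate); the electron-poor dichlorovinyl ether is not oxidised, and the free acid transmetalates to copper far more readily than the ester.

Step 3
Reactants: 6 2,4,6-trimethoxyphenol; 5 [4-[(E)-1,2-dichloroethenyl]oxy-3,5-dimethoxyphenyl]boronic acid
Product: 7 dimer A–B (E)-1,2-dichlorovinyl ether
Conditions: Cu(OAc)2 (2 equiv), pyridine, 4 Å MS, CH2Cl2, dry air, rt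
Reagents that add atoms: none
Why: Chan–Lam coupling, an oxidative copper-mediated C–O coupling at room temperature; phenols with two ortho substituents are competent when the boronic acid is unhindered at boron, as 5 is, and the dichlorovinyl ether is a spectator.

Step 4
Reactants: 7 dimer A–B (E)-1,2-dichlorovinyl ether
Product: 10 dimer A–B ethynyl ether, via chloroethynyl ether 8 (not isolated), via lithium acetylide 9 (not isolated)
Conditions: n-BuLi (2.2 equiv), THF, –78 to –40 °C; H2O
Reagents that add atoms: none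
Why: Deprotonation and loss of LiCl give 8, chlorine–lithium exchange gives acetylide 9 and water gives the terminal ynol ether (the established conversion of dichlorovinyl ethers into alkynyl ethers); vinylic deprotonation at –78 °C is far faster than ring lithiation, and the two ortho methoxy groups shield the ynol ether.

Step 5
Reactants: 10 dimer A–B ethynyl ether
Product: 11 dimer A–B 1-(tributylstannyl)vinyl ether
Conditions: Bu3SnH, Pd(PPh3)4 (cat.), THF, 0 °C to rt
Reagents that add atoms: tributyltin hydride, CCCC[SnH](CCCC)CCCC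
Why: Hydrostannylation catalysed by zerovalent palladium is a syn addition that, with heteroatom-substituted alkynes, should place tin on the oxygen-bearing carbon and give the 1-stannylvinyl ether; nothing else in 10 reacts with the tin hydride.

Step 6
Reactants: 11 dimer A–B 1-(tributylstannyl)vinyl ether; 12 dimethyl squarate
Product: 15 racemic 4-[1-(dimer A–B 4-oxy)vinyl]-2,3-dimethoxy-4-(methoxymethoxy)cyclobut-2-en-1-one, via vinyllithium 13 (not isolated), via lithium alkoxide 14 (not isolated)
Conditions: n-BuLi, THF, –78 °C; added to 12, THF, –78 °C; MeOCH2Cl, –78 to 0 °C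
Reagents that add atoms: chloromethyl methyl ether, COCCl
Why: Tin–lithium exchange gives vinyllithium 13, which adds 1,2 to one carbonyl of 12 (organolithium addition to a squarate ester), and alkoxide 14 is O-alkylated in the same flask (Williamson-type acetal formation); the quaternary carbon is a new stereocentre formed without control, so 15 is racemic, which is harmless because step 7 destroys it.

Step 7
Reactants: 15 racemic 4-[1-(dimer A–B 4-oxy)vinyl]-2,3-dimethoxy-4-(methoxymethoxy)cyclobut-2-en-1-one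
Product: 18 trimer A–C with ring C as 5-hydroxy-3,4-dimethoxy-2-(methoxymethoxy)phenyl, via dienylketene 16 (not isolated), via cyclohexadienone 17 (not isolated)
Conditions: degassed toluene, 110 °C, argon
Reagents that add atoms: none
Why: Thermal ring expansion of a 4-alkenyl-4-alkoxycyclobutenone: conrotatory 4-pi opening with the acetal oxygen turning outward gives ketene 16, 6-pi electrocyclisation gives dienone 17 and enolisation gives the phenol; ring C appears with C1 already on the B4 oxygen, C5–OH free and C2–O protected.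

Step 8
Reactants: 18 trimer A–C with ring C as 5-hydroxy-3,4-dimethoxy-2-(methoxymethoxy)phenyl
Product: 20 trimer A–C phenol with free C2 hydroxyl, via methyl ether 19 (not isolated)
Conditions: K2CO3, MeI, MeCN, 40 °C; then 6 M HCl, MeOH, 50 °C
Reagents that add atoms: iodomethane, CI
Why: Williamson methylation caps the unhindered C5 phenol, then acid-catalysed acetal exchange with methanol removes the methoxymethyl group in the same flask; aryl methyl and diaryl ethers are inert to both, and no base remains when the C2 phenol appears.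

Step 9
Reactants: 20 trimer A–C phenol with free C2 hydroxyl; 5 [4-[(E)-1,2-dichloroethenyl]oxy-3,5-dimethoxyphenyl]boronic acid
Product: 21 tetramer A–D (E)-1,2-dichlorovinyl ether
Conditions: Cu(OAc)2 (2 equiv), pyridine, 4 Å MS, CH2Cl2, dry air, rt
Reagents that add atoms: none
Why: Chan–Lam coupling as in step 3; the C2 phenol, flanked by an aryloxy and a methoxy group, is in the same steric class as 6, and ring D arrives with its 4-oxygen already carrying the masked alkyne.

Step 10
Reactants: 21 tetramer A–D (E)-1,2-dichlorovinyl ether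
Product: 24 tetramer A–D ethynyl ether, via chloroethynyl ether 22 (not isolated), via lithium acetylide 23 (not isolated)
Conditions: n-BuLi (2.2 equiv), THF, –78 to –40 °C; H2O
Reagents that add atoms: none
Why: Elimination and chlorine–lithium exchange as in step 4 (dichlorovinyl ether to ynol ether); the molecule holds only aryl methyl and diaryl ethers besides the reacting group, none of which is attacked at –78 °C.

Step 11
Reactants: 24 tetramer A–D ethynyl ether
Product: 25 tetramer A–D 1-(tributylstannyl)vinyl ether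
Conditions: Bu3SnH, Pd(PPh3)4 (cat.), THF, 0 °C to rt
Reagents that add atoms: tributyltin hydride, CCCC[SnH](CCCC)CCCC
Why: Hydrostannylation catalysed by zerovalent palladium as in step 5, with tin expected on the oxygen-bearing carbon.

Step 12
Reactants: 25 tetramer A–D 1-(tributylstannyl)vinyl ether; 12 dimethyl squarate
Product: 28 racemic 4-[1-(tetramer A–D 4-oxy)vinyl]-2,3-dimethoxy-4-(methoxymethoxy)cyclobut-2-en-1-one, via vinyllithium 26 (not isolated), via lithium alkoxide 27 (not isolated)
Conditions: n-BuLi, THF, –78 °C; added to 12, THF, –78 °C; MeOCH2Cl, –78 to 0 °C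
Reagents that add atoms: chloromethyl methyl ether, COCCl
Why: Tin–lithium exchange, 1,2-addition to the squarate and capture of the alkoxide as in step 6; the new quaternary stereocentre is uncontrolled (racemic) and is removed in step 13.

Step 13
Reactants: 28 racemic 4-[1-(tetramer A–D 4-oxy)vinyl]-2,3-dimethoxy-4-(methoxymethoxy)cyclobut-2-en-1-one
Product: 31 pentamer A–E with ring E as 5-hydroxy-3,4-dimethoxy-2-(methoxymethoxy)phenyl, via dienylketene 29 (not isolated), via cyclohexadienone 30 (not isolated)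
Conditions: degassed toluene, 110 °C, argon
Reagents that add atoms: none
Why: Thermal cyclobutenone ring expansion as in step 7 (4-pi opening, 6-pi closure, enolisation), building ring E onto the D4 oxygen.

Step 14
Reactants: 31 pentamer A–E with ring E as 5-hydroxy-3,4-dimethoxy-2-(methoxymethoxy)phenyl
Product: 33 pentamer A–E phenol with free E2 hydroxyl, via methyl ether 32 (not isolated)
Conditions: K2CO3, MeI, MeCN, 40 °C; then 6 M HCl, MeOH, 50 °C
Reagents that add atoms: iodomethane, CI
Why: Williamson methylation of the E5 phenol followed by acid-catalysed removal of the methoxymethyl acetal, as in step 8.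

Step 15
Reactants: 33 pentamer A–E phenol with free E2 hydroxyl; 5 [4-[(E)-1,2-dichloroethenyl]oxy-3,5-dimethoxyphenyl]boronic acid
Product: 34 hexamer A–F (E)-1,2-dichlorovinyl ether
Conditions: Cu(OAc)2 (2 equiv), pyridine, 4 Å MS, CH2Cl2, dry air, rt
Reagents that add atoms: none
Why: Chan–Lam coupling as in steps 3 and 9; ring F is attached through E2–O–F1 with F4–O already masked as the alkyne precursor, so no free hexamer phenol is needed.

Step 16
Reactants: 34 hexamer A–F (E)-1,2-dichlorovinyl ether
Product: 37 hexamer A–F ethynyl ether, via chloroethynyl ether 35 (not isolated), via lithium acetylide 36 (not isolated)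
Conditions: n-BuLi (2.2 equiv), THF, –78 to –40 °C; H2O
Reagents that add atoms: none
Why: Elimination and chlorine–lithium exchange as in steps 4 and 10, giving the ynol ether.

Step 17
Reactants: 37 hexamer A–F ethynyl ether
Product: 38 hexamer A–F 1-(tributylstannyl)vinyl ether
Conditions: Bu3SnH, Pd(PPh3)4 (cat.), THF, 0 °C to rt
Reagents that add atoms: tributyltin hydride, CCCC[SnH](CCCC)CCCC
Why: Hydrostannylation catalysed by zerovalent palladium as in steps 5 and 11, with tin expected on the oxygen-bearing carbon.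

Step 18
Reactants: 38 hexamer A–F 1-(tributylstannyl)vinyl ether; 12 dimethyl squarate
Product: 41 racemic 4-[1-(hexamer A–F 4-oxy)vinyl]-2,3-dimethoxy-4-(methoxymethoxy)cyclobut-2-en-1-one, via vinyllithium 39 (not isolated), via lithium alkoxide 40 (not isolated)
Conditions: n-BuLi, THF, –78 °C; added to 12, THF, –78 °C; MeOCH2Cl, –78 to 0 °C
Reagents that add atoms: chloromethyl methyl ether, COCCl
Why: Tin–lithium exchange, 1,2-addition of the vinyllithium to the squarate and in-flask O-alkylation as in steps 6 and 12; the quaternary stereocentre is formed without control (racemic) and is removed in step 19.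

Step 19
Reactants: 41 racemic 4-[1-(hexamer A–F 4-oxy)vinyl]-2,3-dimethoxy-4-(methoxymethoxy)cyclobut-2-en-1-one
Product: 44 heptamer A–G with ring G as 5-hydroxy-3,4-dimethoxy-2-(methoxymethoxy)phenyl, via dienylketene 42 (not isolated), via cyclohexadienone 43 (not isolated)
Conditions: degassed toluene, 110 °C, argon
Reagents that add atoms: none
Why: Heating opens the C1–C4 bond of the cyclobutenone in a conrotatory 4-pi electrocyclic reaction to dienylketene 42. Torquoselectivity sends the donor oxygen on C4 outward, so the 1-aryloxyvinyl group turns inward and lies cis to the ketene. A thermal disrotatory 6-pi electrocyclisation then joins the ketene carbon (G5) to the terminal methylene (G6) and closes the six-membered carbocycle as cyclohexa-2,4-dienone 43; enolisation, driven by aromatisation, gives phenol 44. The closest known reaction type is the thermal ring expansion of 4-alkenyl-4-alkoxycyclobutenones from squarate esters to monoprotected hydroquinones, here with an oxygen on the internal vinyl carbon. No stereocentre is formed and the racemic quaternary centre of 41 is lost. Regiochemistry needs no control because it is written into the connectivity: squarate carbons become G2 to G5, vinyl carbons G1 and G6, the carbonyl oxygen becomes the free G5 hydroxyl and the acetal oxygen stays on G2. The only selectivity required is the outward rotation of oxygen, inherent to 4-alkoxycyclobutenones; exclusion of air and protic nucleophiles protects ketene 42 and the electron-rich phenol.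

Step 20
Reactants: 44 heptamer A–G with ring G as 5-hydroxy-3,4-dimethoxy-2-(methoxymethoxy)phenyl
Product: 46 heptamer A–G phenol with free G2 hydroxyl, via methyl ether 45 (not isolated)
Conditions: K2CO3, MeI, MeCN, 40 °C; then 6 M HCl, MeOH, 50 °C
Reagents that add atoms: iodomethane, CI
Why: Williamson methylation of the unhindered G5 phenol, then acid-catalysed acetal exchange frees the G2 hydroxyl, as in steps 8 and 14.

Step 21
Reactants: 46 heptamer A–G phenol with free G2 hydroxyl; 47 3,4,5-trimethoxyphenylboronic acid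
Product: 48 permethylated octamer A–H
Conditions: Cu(OAc)2 (2 equiv), pyridine, 4 Å MS, CH2Cl2, dry air, rt
Reagents that add atoms: none
Why: Chan–Lam coupling of a doubly ortho-substituted phenol with a boronic acid that is unhindered at boron forms G2–O–H1 at room temperature without disturbing any other ether.

Step 22
Reactants: 48 permethylated octamer A–H
Product: 49 target octamer, CNP0206369.0
Conditions: BBr3 (excess), CH2Cl2, –78 °C to rt; MeOH then H2O, argon
Reagents that add atoms: none
Why: Lewis-acid-mediated cleavage of aryl methyl ethers: boron binds each ether oxygen and bromide attacks the methyl carbon; the diaryl ether bonds have no sp3 carbon and are not cleaved, and acidic, air-free work-up protects the polyphenol.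

## Compound list

1 | 2,6-dimethoxy-4-(4,4,5,5-tetramethyl-1,3,2-dioxaborolan-2-yl)phenol | COc1cc(B2OC(C)(C)C(C)(C)O2)cc(OC)c1O | starting material
2 | trichloroethylene | ClC=C(Cl)Cl | starting material
3 | dichloroacetylene | ClC#CCl | intermediate
4 | 2-[4-[(E)-1,2-dichloroethenyl]oxy-3,5-dimethoxyphenyl]-4,4,5,5-tetramethyl-1,3,2-dioxaborolane | COc1cc(B2OC(C)(C)C(C)(C)O2)cc(OC)c1O/C(Cl)=C\Cl | intermediate
5 | [4-[(E)-1,2-dichloroethenyl]oxy-3,5-dimethoxyphenyl]boronic acid | COc1cc(B(O)O)cc(OC)c1O/C(Cl)=C\Cl | intermediate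
6 | 2,4,6-trimethoxyphenol | COc1cc(OC)c(O)c(OC)c1 | starting material
7 | dimer A–B (E)-1,2-dichlorovinyl ether: 2-[4-[(E)-1,2-dichloroethenyl]oxy-3,5-dimethoxyphenoxy]-1,3,5-trimethoxybenzene | COc1cc(OC)c(Oc2cc(OC)c(O/C(Cl)=C\Cl)c(OC)c2)c(OC)c1 | intermediate
8 | dimer A–B chloroethynyl ether: 2-[4-(chloroethynyloxy)-3,5-dimethoxyphenoxy]-1,3,5-trimethoxybenzene | COc1cc(OC)c(Oc2cc(OC)c(OC#CCl)c(OC)c2)c(OC)c1 | intermediate
9 | dimer A–B lithium acetylide: lithium 2-[2,6-dimethoxy-4-(2,4,6-trimethoxyphenoxy)phenoxy]ethynide | COc1cc(OC)c(Oc2cc(OC)c(OC#C[Li])c(OC)c2)c(OC)c1 | intermediate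
10 | dimer A–B ethynyl ether: 2-(4-ethynyloxy-3,5-dimethoxyphenoxy)-1,3,5-trimethoxybenzene | COc1cc(OC)c(Oc2cc(OC)c(OC#C)c(OC)c2)c(OC)c1 | intermediate
11 | dimer A–B 1-(tributylstannyl)vinyl ether: tributyl[1-[2,6-dimethoxy-4-(2,4,6-trimethoxyphenoxy)phenoxy]ethenyl]stannane | COc1cc(OC)c(Oc2cc(OC)c(OC(=C)[Sn](CCCC)(CCCC)CCCC)c(OC)c2)c(OC)c1 | intermediate
12 | dimethyl squarate (3,4-dimethoxycyclobut-3-ene-1,2-dione) | COC1=C(OC)C(=O)C1=O | starting material
13 | dimer A–B 1-lithiovinyl ether | COc1cc(OC)c(Oc2cc(OC)c(OC(=C)[Li])c(OC)c2)c(OC)c1 | intermediate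
14 | racemic lithium 1-[1-(dimer A–B 4-oxy)vinyl]-2,3-dimethoxy-4-oxocyclobut-2-en-1-olate | COc1cc(OC)c(Oc2cc(OC)c(OC(=C)C3(O[Li])C(=O)C(OC)=C3OC)c(OC)c2)c(OC)c1 | intermediate
15 | racemic 4-[1-(dimer A–B 4-oxy)vinyl]-2,3-dimethoxy-4-(methoxymethoxy)cyclobut-2-en-1-one | COc1cc(OC)c(Oc2cc(OC)c(OC(=C)C3(OCOC)C(=O)C(OC)=C3OC)c(OC)c2)c(OC)c1 | intermediate
16 | (3Z)-5-(dimer A–B 4-oxy)-2,3-dimethoxy-4-(methoxymethoxy)hexa-1,3,5-trien-1-one (dienylketene) | COc1cc(OC)c(Oc2cc(OC)c(OC(=C)/C(OCOC)=C(OC)\C(OC)=C=O)c(OC)c2)c(OC)c1 | intermediate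
17 | 5-(dimer A–B 4-oxy)-2,3-dimethoxy-4-(methoxymethoxy)cyclohexa-2,4-dien-1-one | COc1cc(OC)c(Oc2cc(OC)c(OC3=C(OCOC)C(OC)=C(OC)C(=O)C3)c(OC)c2)c(OC)c1 | intermediate
18 | trimer A–C, ring C as 5-hydroxy-3,4-dimethoxy-2-(methoxymethoxy)phenyl on the B4 oxygen | COc1cc(OC)c(Oc2cc(OC)c(Oc3cc(O)c(OC)c(OC)c3OCOC)c(OC)c2)c(OC)c1 | intermediate
19 | trimer A–C, ring C as 3,4,5-trimethoxy-2-(methoxymethoxy)phenyl | COc1cc(OC)c(Oc2cc(OC)c(Oc3cc(OC)c(OC)c(OC)c3OCOC)c(OC)c2)c(OC)c1 | intermediate
20 | trimer A–C phenol, ring C as 2-hydroxy-3,4,5-trimethoxyphenyl | COc1cc(OC)c(Oc2cc(OC)c(Oc3cc(OC)c(OC)c(OC)c3O)c(OC)c2)c(OC)c1 | intermediate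
21 | tetramer A–D (E)-1,2-dichlorovinyl ether (on the D4 oxygen) | COc1cc(OC)c(Oc2cc(OC)c(Oc3cc(OC)c(OC)c(OC)c3Oc3cc(OC)c(O/C(Cl)=C\Cl)c(OC)c3)c(OC)c2)c(OC)c1 | intermediate
22 | tetramer A–D chloroethynyl ether | COc1cc(OC)c(Oc2cc(OC)c(Oc3cc(OC)c(OC)c(OC)c3Oc3cc(OC)c(OC#CCl)c(OC)c3)c(OC)c2)c(OC)c1 | intermediate
23 | tetramer A–D lithium acetylide (lithium on the terminal alkyne carbon) | COc1cc(OC)c(Oc2cc(OC)c(Oc3cc(OC)c(OC)c(OC)c3Oc3cc(OC)c(OC#C[Li])c(OC)c3)c(OC)c2)c(OC)c1 | intermediate
24 | tetramer A–D ethynyl ether | COc1cc(OC)c(Oc2cc(OC)c(Oc3cc(OC)c(OC)c(OC)c3Oc3cc(OC)c(OC#C)c(OC)c3)c(OC)c2)c(OC)c1 | intermediate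
25 | tetramer A–D 1-(tributylstannyl)vinyl ether | COc1cc(OC)c(Oc2cc(OC)c(Oc3cc(OC)c(OC)c(OC)c3Oc3cc(OC)c(OC(=C)[Sn](CCCC)(CCCC)CCCC)c(OC)c3)c(OC)c2)c(OC)c1 | intermediate
26 | tetramer A–D 1-lithiovinyl ether | COc1cc(OC)c(Oc2cc(OC)c(Oc3cc(OC)c(OC)c(OC)c3Oc3cc(OC)c(OC(=C)[Li])c(OC)c3)c(OC)c2)c(OC)c1 | intermediate
27 | racemic lithium 1-[1-(tetramer A–D 4-oxy)vinyl]-2,3-dimethoxy-4-oxocyclobut-2-en-1-olate | COc1cc(OC)c(Oc2cc(OC)c(Oc3cc(OC)c(OC)c(OC)c3Oc3cc(OC)c(OC(=C)C4(O[Li])C(=O)C(OC)=C4OC)c(OC)c3)c(OC)c2)c(OC)c1 | intermediate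
28 | racemic 4-[1-(tetramer A–D 4-oxy)vinyl]-2,3-dimethoxy-4-(methoxymethoxy)cyclobut-2-en-1-one | COc1cc(OC)c(Oc2cc(OC)c(Oc3cc(OC)c(OC)c(OC)c3Oc3cc(OC)c(OC(=C)C4(OCOC)C(=O)C(OC)=C4OC)c(OC)c3)c(OC)c2)c(OC)c1 | intermediate
29 | (3Z)-5-(tetramer A–D 4-oxy)-2,3-dimethoxy-4-(methoxymethoxy)hexa-1,3,5-trien-1-one (dienylketene) | COc1cc(OC)c(Oc2cc(OC)c(Oc3cc(OC)c(OC)c(OC)c3Oc3cc(OC)c(OC(=C)/C(OCOC)=C(OC)\C(OC)=C=O)c(OC)c3)c(OC)c2)c(OC)c1 | intermediate
30 | 5-(tetramer A–D 4-oxy)-2,3-dimethoxy-4-(methoxymethoxy)cyclohexa-2,4-dien-1-one | COc1cc(OC)c(Oc2cc(OC)c(Oc3cc(OC)c(OC)c(OC)c3Oc3cc(OC)c(OC4=C(OCOC)C(OC)=C(OC)C(=O)C4)c(OC)c3)c(OC)c2)c(OC)c1 | intermediate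
31 | pentamer A–E, ring E as 5-hydroxy-3,4-dimethoxy-2-(methoxymethoxy)phenyl on the D4 oxygen | COc1cc(OC)c(Oc2cc(OC)c(Oc3cc(OC)c(OC)c(OC)c3Oc3cc(OC)c(Oc4cc(O)c(OC)c(OC)c4OCOC)c(OC)c3)c(OC)c2)c(OC)c1 | intermediate
32 | pentamer A–E, ring E as 3,4,5-trimethoxy-2-(methoxymethoxy)phenyl | COc1cc(OC)c(Oc2cc(OC)c(Oc3cc(OC)c(OC)c(OC)c3Oc3cc(OC)c(Oc4cc(OC)c(OC)c(OC)c4OCOC)c(OC)c3)c(OC)c2)c(OC)c1 | intermediate
33 | pentamer A–E phenol, ring E as 2-hydroxy-3,4,5-trimethoxyphenyl | COc1cc(OC)c(Oc2cc(OC)c(Oc3cc(OC)c(OC)c(OC)c3Oc3cc(OC)c(Oc4cc(OC)c(OC)c(OC)c4O)c(OC)c3)c(OC)c2)c(OC)c1 | intermediate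
34 | hexamer A–F (E)-1,2-dichlorovinyl ether (on the F4 oxygen) | COc1cc(OC)c(Oc2cc(OC)c(Oc3cc(OC)c(OC)c(OC)c3Oc3cc(OC)c(Oc4cc(OC)c(OC)c(OC)c4Oc4cc(OC)c(O/C(Cl)=C\Cl)c(OC)c4)c(OC)c3)c(OC)c2)c(OC)c1 | intermediate
35 | hexamer A–F chloroethynyl ether | COc1cc(OC)c(Oc2cc(OC)c(Oc3cc(OC)c(OC)c(OC)c3Oc3cc(OC)c(Oc4cc(OC)c(OC)c(OC)c4Oc4cc(OC)c(OC#CCl)c(OC)c4)c(OC)c3)c(OC)c2)c(OC)c1 | intermediate
36 | hexamer A–F lithium acetylide (lithium on the terminal alkyne carbon) | COc1cc(OC)c(Oc2cc(OC)c(Oc3cc(OC)c(OC)c(OC)c3Oc3cc(OC)c(Oc4cc(OC)c(OC)c(OC)c4Oc4cc(OC)c(OC#C[Li])c(OC)c4)c(OC)c3)c(OC)c2)c(OC)c1 | intermediate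
37 | hexamer A–F ethynyl ether | COc1cc(OC)c(Oc2cc(OC)c(Oc3cc(OC)c(OC)c(OC)c3Oc3cc(OC)c(Oc4cc(OC)c(OC)c(OC)c4Oc4cc(OC)c(OC#C)c(OC)c4)c(OC)c3)c(OC)c2)c(OC)c1 | intermediate
38 | hexamer A–F 1-(tributylstannyl)vinyl ether | COc1cc(OC)c(Oc2cc(OC)c(Oc3cc(OC)c(OC)c(OC)c3Oc3cc(OC)c(Oc4cc(OC)c(OC)c(OC)c4Oc4cc(OC)c(OC(=C)[Sn](CCCC)(CCCC)CCCC)c(OC)c4)c(OC)c3)c(OC)c2)c(OC)c1 | intermediate
39 | hexamer A–F 1-lithiovinyl ether | COc1cc(OC)c(Oc2cc(OC)c(Oc3cc(OC)c(OC)c(OC)c3Oc3cc(OC)c(Oc4cc(OC)c(OC)c(OC)c4Oc4cc(OC)c(OC(=C)[Li])c(OC)c4)c(OC)c3)c(OC)c2)c(OC)c1 | intermediate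
40 | racemic lithium 1-[1-(hexamer A–F 4-oxy)vinyl]-2,3-dimethoxy-4-oxocyclobut-2-en-1-olate | COc1cc(OC)c(Oc2cc(OC)c(Oc3cc(OC)c(OC)c(OC)c3Oc3cc(OC)c(Oc4cc(OC)c(OC)c(OC)c4Oc4cc(OC)c(OC(=C)C5(O[Li])C(=O)C(OC)=C5OC)c(OC)c4)c(OC)c3)c(OC)c2)c(OC)c1 | intermediate
41 | racemic 4-[1-(hexamer A–F 4-oxy)vinyl]-2,3-dimethoxy-4-(methoxymethoxy)cyclobut-2-en-1-one (key-step precursor) | COc1cc(OC)c(Oc2cc(OC)c(Oc3cc(OC)c(OC)c(OC)c3Oc3cc(OC)c(Oc4cc(OC)c(OC)c(OC)c4Oc4cc(OC)c(OC(=C)C5(OCOC)C(=O)C(OC)=C5OC)c(OC)c4)c(OC)c3)c(OC)c2)c(OC)c1 | intermediate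
42 | (3Z)-5-(hexamer A–F 4-oxy)-2,3-dimethoxy-4-(methoxymethoxy)hexa-1,3,5-trien-1-one (dienylketene) | COc1cc(OC)c(Oc2cc(OC)c(Oc3cc(OC)c(OC)c(OC)c3Oc3cc(OC)c(Oc4cc(OC)c(OC)c(OC)c4Oc4cc(OC)c(OC(=C)/C(OCOC)=C(OC)\C(OC)=C=O)c(OC)c4)c(OC)c3)c(OC)c2)c(OC)c1 | intermediate
43 | 5-(hexamer A–F 4-oxy)-2,3-dimethoxy-4-(methoxymethoxy)cyclohexa-2,4-dien-1-one | COc1cc(OC)c(Oc2cc(OC)c(Oc3cc(OC)c(OC)c(OC)c3Oc3cc(OC)c(Oc4cc(OC)c(OC)c(OC)c4Oc4cc(OC)c(OC5=C(OCOC)C(OC)=C(OC)C(=O)C5)c(OC)c4)c(OC)c3)c(OC)c2)c(OC)c1 | intermediate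
44 | heptamer A–G, ring G as 5-hydroxy-3,4-dimethoxy-2-(methoxymethoxy)phenyl on the F4 oxygen (key-step product) | COc1cc(OC)c(Oc2cc(OC)c(Oc3cc(OC)c(OC)c(OC)c3Oc3cc(OC)c(Oc4cc(OC)c(OC)c(OC)c4Oc4cc(OC)c(Oc5cc(O)c(OC)c(OC)c5OCOC)c(OC)c4)c(OC)c3)c(OC)c2)c(OC)c1 | intermediate
45 | heptamer A–G, ring G as 3,4,5-trimethoxy-2-(methoxymethoxy)phenyl | COc1cc(OC)c(Oc2cc(OC)c(Oc3cc(OC)c(OC)c(OC)c3Oc3cc(OC)c(Oc4cc(OC)c(OC)c(OC)c4Oc4cc(OC)c(Oc5cc(OC)c(OC)c(OC)c5OCOC)c(OC)c4)c(OC)c3)c(OC)c2)c(OC)c1 | intermediate
46 | heptamer A–G phenol, ring G as 2-hydroxy-3,4,5-trimethoxyphenyl | COc1cc(OC)c(Oc2cc(OC)c(Oc3cc(OC)c(OC)c(OC)c3Oc3cc(OC)c(Oc4cc(OC)c(OC)c(OC)c4Oc4cc(OC)c(Oc5cc(OC)c(OC)c(OC)c5O)c(OC)c4)c(OC)c3)c(OC)c2)c(OC)c1 | intermediate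
47 | 3,4,5-trimethoxyphenylboronic acid | COc1cc(B(O)O)cc(OC)c1OC | starting material
48 | permethylated octamer A–H (twenty-one methyl ethers) | COc1cc(OC)c(Oc2cc(OC)c(Oc3cc(OC)c(OC)c(OC)c3Oc3cc(OC)c(Oc4cc(OC)c(OC)c(OC)c4Oc4cc(OC)c(Oc5cc(OC)c(OC)c(OC)c5Oc5cc(OC)c(OC)c(OC)c5)c(OC)c4)c(OC)c3)c(OC)c2)c(OC)c1 | intermediate
49 | target octamer CNP0206369.0 (twenty-one free hydroxyls, no stereocentre) | Oc1cc(O)c(Oc2cc(O)c(Oc3cc(O)c(O)c(O)c3Oc3cc(O)c(Oc4cc(O)c(O)c(O)c4Oc4cc(O)c(Oc5cc(O)c(O)c(O)c5Oc5cc(O)c(O)c(O)c5)c(O)c4)c(O)c3)c(O)c2)c(O)c1 | target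

## Step count and least certain steps

Total step count: 22. Longest linear sequence: 22 steps (1 to 49; compounds 2, 6, 12 and 47 are bought, and 5 is used in steps 3, 9 and 15).

**Step 19 (key step).**
- What may go wrong: loss of ketene 42 to dimerisation or to capture by traces of water before it cyclises; slow closure because the very large aryloxy group on the internal vinyl carbon twists the diene out of plane; and air oxidation of the electron-rich phenol at 110 °C.
- Fallback (sets out from 37, returns at 46): ring G is attached by substitution chemistry instead of being built. Acid-catalysed hydration of ynol ether 37 (TsOH, wet THF) gives the hexamer A–F aryl acetate F1, and K2CO3 in methanol frees the hexamer A–F phenol F2. 6-Fluoro-2,3,4-trimethoxybenzaldehyde F3 is made by Rieche formylation (Cl2CHOMe, TiCl4) of 5-fluoro-1,2,3-trimethoxybenzene. The phenoxide of F2 attacks F3 (K2CO3, DMF, 120 °C; nucleophilic aromatic substitution of a fluoride ortho to a formyl group) to give the heptamer A–G 2-formyl-3,4,5-trimethoxyphenyl ether F4. Baeyer–Villiger oxidation with 3-chloroperbenzoic acid gives the heptamer aryl formate F5, and methanolysis (K2CO3, MeOH) gives 46.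

**Step 18 (and its counterparts, steps 6 and 12).**
- What may go wrong: incomplete O-alkylation of the hindered tertiary lithium alkoxide, with ring opening of the alkoxide on warming; and protonation of the basic, carbenoid-like vinyllithium by ring positions flanked by two methoxy groups before it reaches the squarate.
- Fallback (sets out from 38, returns at 46): the exchange and addition are run as before, but alkoxide 40 is protonated at –78 °C (aqueous NH4Cl) and the racemic hexamer hydroxycyclobutenone F6 is isolated. Silylation of the tertiary alcohol (t-BuMe2SiOTf, 2,6-lutidine, CH2Cl2) gives the tert-butyldimethylsilyl ether F7. Its ring expansion in toluene at 110 °C gives the heptamer phenol with a silyl ether on G2, F8. Methylation (K2CO3, MeI, acetone) gives the G5 methyl ether F9, and Bu4NF in THF frees the G2 phenol 46.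

**Step 17 (and steps 5 and 11).**
- What may go wrong: addition with the opposite regiochemistry (tin on the terminal carbon) or double stannylation, and loss of the aryl ynol ether by hydration or oligomerisation on the catalyst.
- Fallback (sets out from 37, returns at 39 and thereby at 41): Markovnikov addition of HBr (1 equiv, CH2Cl2, –78 °C) to the ynol ether gives the hexamer A–F 1-bromovinyl ether F10. Bromine–lithium exchange with t-BuLi (2 equiv, THF, –78 °C) gives vinyllithium 39, which is carried on as in step 18.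

**Step 21 (the same caveat holds for steps 3, 9 and 15).**
- What may go wrong: slow coupling at a phenol flanked by an aryloxy and a methoxy group, while the boronic acid is consumed by protodeboronation, homocoupling and oxidation, and the electron-rich phenol is oxidised by divalent copper.
- Fallback (sets out from 46, returns at 48): an Ullmann-type coupling of 46 with commercial 5-iodo-1,2,3-trimethoxybenzene (CuI, picolinic acid, K3PO4, DMSO, 90 °C) forms the same G2–O–H1 bond by an aryl halide route. This fallback makes no new compound (F0).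

**Step 22.**
- What may go wrong: incomplete cleavage of the twenty-one ethers, giving mixtures of partly methylated congeners; precipitation of borate complexes before cleavage is complete; and air oxidation of rings C, E, G and H during work-up and purification.
- Fallback (sets out from 48, returns at 49): after the BBr3 treatment and methanol quench, the crude polyphenol is acetylated (Ac2O, pyridine) to the henicosaacetate of the octamer F11. This is stable to air and can be purified on silica, with under-cleaved material separated and resubmitted. Acid-catalysed methanolysis (HCl generated from AcCl in MeOH, argon) then releases 49.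

## Further compounds

F1 | step 19 | hexamer A–F aryl acetate (acetate on the F4 oxygen) | COc1cc(OC)c(Oc2cc(OC)c(Oc3cc(OC)c(OC)c(OC)c3Oc3cc(OC)c(Oc4cc(OC)c(OC)c(OC)c4Oc4cc(OC)c(OC(C)=O)c(OC)c4)c(OC)c3)c(OC)c2)c(OC)c1
F2 | step 19 | hexamer A–F phenol (free F4 hydroxyl) | COc1cc(OC)c(Oc2cc(OC)c(Oc3cc(OC)c(OC)c(OC)c3Oc3cc(OC)c(Oc4cc(OC)c(OC)c(OC)c4Oc4cc(OC)c(O)c(OC)c4)c(OC)c3)c(OC)c2)c(OC)c1
F3 | step 19 | 6-fluoro-2,3,4-trimethoxybenzaldehyde | COc1cc(F)c(C=O)c(OC)c1OC
F4 | step 19 | heptamer A–G, ring G as 2-formyl-3,4,5-trimethoxyphenyl | COc1cc(OC)c(Oc2cc(OC)c(Oc3cc(OC)c(OC)c(OC)c3Oc3cc(OC)c(Oc4cc(OC)c(OC)c(OC)c4Oc4cc(OC)c(Oc5cc(OC)c(OC)c(OC)c5C=O)c(OC)c4)c(OC)c3)c(OC)c2)c(OC)c1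
F5 | step 19 | heptamer A–G, ring G as 2-formyloxy-3,4,5-trimethoxyphenyl | COc1cc(OC)c(Oc2cc(OC)c(Oc3cc(OC)c(OC)c(OC)c3Oc3cc(OC)c(Oc4cc(OC)c(OC)c(OC)c4Oc4cc(OC)c(Oc5cc(OC)c(OC)c(OC)c5OC=O)c(OC)c4)c(OC)c3)c(OC)c2)c(OC)c1
F6 | step 18 | racemic 4-hydroxy-4-[1-(hexamer A–F 4-oxy)vinyl]-2,3-dimethoxycyclobut-2-en-1-one | COc1cc(OC)c(Oc2cc(OC)c(Oc3cc(OC)c(OC)c(OC)c3Oc3cc(OC)c(Oc4cc(OC)c(OC)c(OC)c4Oc4cc(OC)c(OC(=C)C5(O)C(=O)C(OC)=C5OC)c(OC)c4)c(OC)c3)c(OC)c2)c(OC)c1
F7 | step 18 | racemic 4-(tert-butyldimethylsilyloxy)-4-[1-(hexamer A–F 4-oxy)vinyl]-2,3-dimethoxycyclobut-2-en-1-one | COc1cc(OC)c(Oc2cc(OC)c(Oc3cc(OC)c(OC)c(OC)c3Oc3cc(OC)c(Oc4cc(OC)c(OC)c(OC)c4Oc4cc(OC)c(OC(=C)C5(O[Si](C)(C)C(C)(C)C)C(=O)C(OC)=C5OC)c(OC)c4)c(OC)c3)c(OC)c2)c(OC)c1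
F8 | step 18 | heptamer A–G, ring G as 2-(tert-butyldimethylsilyloxy)-5-hydroxy-3,4-dimethoxyphenyl | COc1cc(OC)c(Oc2cc(OC)c(Oc3cc(OC)c(OC)c(OC)c3Oc3cc(OC)c(Oc4cc(OC)c(OC)c(OC)c4Oc4cc(OC)c(Oc5cc(O)c(OC)c(OC)c5O[Si](C)(C)C(C)(C)C)c(OC)c4)c(OC)c3)c(OC)c2)c(OC)c1
F9 | step 18 | heptamer A–G, ring G as 2-(tert-butyldimethylsilyloxy)-3,4,5-trimethoxyphenyl | COc1cc(OC)c(Oc2cc(OC)c(Oc3cc(OC)c(OC)c(OC)c3Oc3cc(OC)c(Oc4cc(OC)c(OC)c(OC)c4Oc4cc(OC)c(Oc5cc(OC)c(OC)c(OC)c5O[Si](C)(C)C(C)(C)C)c(OC)c4)c(OC)c3)c(OC)c2)c(OC)c1
F10 | step 17 | hexamer A–F 1-bromovinyl ether | COc1cc(OC)c(Oc2cc(OC)c(Oc3cc(OC)c(OC)c(OC)c3Oc3cc(OC)c(Oc4cc(OC)c(OC)c(OC)c4Oc4cc(OC)c(OC(Br)=C)c(OC)c4)c(OC)c3)c(OC)c2)c(OC)c1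
F0 | step 21 | none | none
F11 | step 22 | henicosaacetate of the target octamer | CC(=O)Oc1cc(OC(C)=O)c(Oc2cc(OC(C)=O)c(Oc3cc(OC(C)=O)c(OC(C)=O)c(OC(C)=O)c3Oc3cc(OC(C)=O)c(Oc4cc(OC(C)=O)c(OC(C)=O)c(OC(C)=O)c4Oc4cc(OC(C)=O)c(Oc5cc(OC(C)=O)c(OC(C)=O)c(OC(C)=O)c5Oc5cc(OC(C)=O)c(OC(C)=O)c(OC(C)=O)c5)c(OC(C)=O)c4)c(OC(C)=O)c3)c(OC(C)=O)c2)c(OC(C)=O)c1
A1 | alternative 1 | 3,4-difluoro-6-methoxyphthalaldehyde | COc1cc(F)c(F)c(C=O)c1C=O
A2 | alternative 1 | permethylated tetramer A–D phenol (free D4 hydroxyl) | COc1cc(OC)c(Oc2cc(OC)c(Oc3cc(OC)c(OC)c(OC)c3Oc3cc(OC)c(O)c(OC)c3)c(OC)c2)c(OC)c1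
A3 | alternative 1 | permethylated trimer F–H phenol (free F1 hydroxyl) | Oc1cc(OC)c(Oc2cc(OC)c(OC)c(OC)c2Oc2cc(OC)c(OC)c(OC)c2)c(OC)c1
A4 | alternative 1 | octamer with ring E as 3,4-diformyl-5-methoxy, all other hydroxyls as methyl ethers | COc1cc(OC)c(Oc2cc(OC)c(Oc3cc(OC)c(OC)c(OC)c3Oc3cc(OC)c(Oc4cc(OC)c(C=O)c(C=O)c4Oc4cc(OC)c(Oc5cc(OC)c(OC)c(OC)c5Oc5cc(OC)c(OC)c(OC)c5)c(OC)c4)c(OC)c3)c(OC)c2)c(OC)c1
A5 | alternative 2 | dimethyl 4-(permethylated heptamer B–H 1-oxy)-3,5-dioxoheptanedioate | COC(=O)CC(=O)C(Oc1cc(OC)c(Oc2cc(OC)c(OC)c(OC)c2Oc2cc(OC)c(Oc3cc(OC)c(OC)c(OC)c3Oc3cc(OC)c(Oc4cc(OC)c(OC)c(OC)c4Oc4cc(OC)c(OC)c(OC)c4)c(OC)c3)c(OC)c2)c(OC)c1)C(=O)CC(=O)OC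
A6 | alternative 2 | octamer with ring A as methyl 2,4,6-trihydroxy-3-aryloxybenzoate, rings B to H permethylated | COC(=O)c1c(O)cc(O)c(Oc2cc(OC)c(Oc3cc(OC)c(OC)c(OC)c3Oc3cc(OC)c(Oc4cc(OC)c(OC)c(OC)c4Oc4cc(OC)c(Oc5cc(OC)c(OC)c(OC)c5Oc5cc(OC)c(OC)c(OC)c5)c(OC)c4)c(OC)c3)c(OC)c2)c1O
A7 | alternative 3 | octamer tetraaldehyde (formyl on C4, E4, G4 and H4; seventeen methyl ethers) | COc1cc(OC)c(Oc2cc(OC)c(Oc3cc(OC)c(C=O)c(OC)c3Oc3cc(OC)c(Oc4cc(OC)c(C=O)c(OC)c4Oc4cc(OC)c(Oc5cc(OC)c(C=O)c(OC)c5Oc5cc(OC)c(C=O)c(OC)c5)c(OC)c4)c(OC)c3)c(OC)c2)c(OC)c1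
A8 | alternative 3 | octamer tetraphenol (free hydroxyl on C4, E4, G4 and H4; seventeen methyl ethers) | COc1cc(OC)c(Oc2cc(OC)c(Oc3cc(OC)c(O)c(OC)c3Oc3cc(OC)c(Oc4cc(OC)c(O)c(OC)c4Oc4cc(OC)c(Oc5cc(OC)c(O)c(OC)c5Oc5cc(OC)c(O)c(OC)c5)c(OC)c4)c(OC)c3)c(OC)c2)c(OC)c1
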